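A small charge of free monomer at a loading of 0.5 mol% brings a small charge of initiator with it, and the readings show what that costs.

the same everywhere: initiator 0.5 mol%

| charge | free monomer | remark | time |
|---|---|---|---|
| violet | 0.034 M | run made earlier |  |
| blue | 0.057 M | run made earlier |  |
| grey | 0.12 M | run made earlier |  |
| south-east | 0.031 M |  | 80 min |
| north-east | 0.10 M |  | 80 min |

| violet: time / min | violet: monomer in chains / % | blue: time / min | blue: monomer in chains / % | grey: time / min | grey: monomer in chains / % |
|---|---|---|---|---|---|
| 8.00 | 0 | 4.00 | 0 | 8.00 | 6 |
| 15.0 | 4 | 10.0 | 2 | 15.0 | 17 |
| 25.0 | 4 | 20.0 | 9 | 25.0 | 33 |
| 30.0 | 2 | 30.0 | 14 | 30.0 | 42 |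
| 40.0 | 8 | 40.0 | 24 | 40.0 | 60 |

(each reading ± 1.5 percentage points)

- the average divides the monomer in chains by the number of chains begun, living and dead together
- the analysis behind the earlier runs scatters by 1.5 percentage points, standard deviation
- on the list of suspects stand: free monomer + initiator -> living end + monomer in chains; free monomer + living end -> monomer in chains + living end; initiator + monomer in chains -> spent initiator; free monomer -> uncatalysed product
- the earlier runs do not show the number of chains; that part of a forecast is a guess

1. which of the two ends with the longer chains by the average number of monomer units in a chain (chains begun, living or dead) ("neither" if they lie within 10%) (south-east / north-east / neither)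
2. average number of monomer units in a chain (chains begun, living or dead) at the end, south-east
3. average number of monomer units in a chain (chains begun, living or dead) at the end, north-east

How much enters chains? Take the first-order measure, the logarithm of the charge over what is outside chains. At 40.0 min it reads 0.916 in grey and 0.0834 in violet, a ratio of 11.0, while the squared ratio of charges is 12.5. My reckoning therefore scales grey by the square of the charge, and also takes the square of time. That puts 21.7% in chains in south-east and 92.2% in north-east.

How long are the chains? The full-charge length is one over the loading, 200 units: what a chain holds if every initiator begins one and the whole charge enters chains. This is the number-average degree of polymerisation in that limit. The true fraction in chains times this length is a floor for a flask, since fewer chains mean longer ones; my estimated fractions, which are no bounds, put it near 43.4 for south-east and 184 for north-east.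

Can unused initiator reverse the order? Going round once more, the first listed step begins chains at a rate per initiator in step with free monomer, so my rough estimate sets the ratio of chains begun, as fractions of each flask's initiator, at the charge ratio, 3.23. On that estimate, which is no bound, north-east comes out longer by a factor of 1.32, beyond the margin.

The forecast also says north-east, with 75 (45 to 125) for south-east and 180 (125 to 260) for north-east, and adds: “The split between ki and kp rests only on curve shape, so chain counts are a guess.”

The flask gives 100 for south-east and 238 for north-east.

    free monomer + initiator → living end + monomer in chains (k = 22.0 L mol⁻¹ h⁻¹)
    free monomer + living end → monomer in chains + living end, rate k2*[living end]*[free monomer] (k = 4900 L mol⁻¹ h⁻¹)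
    initiator + monomer in chains → spent initiator (k = 36.0 L mol⁻¹ h⁻¹)
    free monomer → uncatalysed product (k = 0.0630 h⁻¹)

At 80 min, south-east keeps 39.3% of its initiator and north-east 2.54%. North-east's 79.8% in chains makes a floor of 160, and its length stands 1.49 times above that. A neighbour of north-east charged at 0.025 M, same loading, holds 19.3% in chains, a floor of 38.6, and reaches 82.0.

The data stem from a simulated flask on assumed constants; scatter was added.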